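## The problem

Target 21 is a flavone whose ring A is fully substituted. C5, C6, C7, C8 and C8a all carry oxygen, C4a carries the pyranone carbonyl, and only the C6 oxygen is a free hydroxyl, lying between the C5 and C7 methoxyls. Ring B is attached to C2 through C1' and is flanked by a hydroxyl (C2') and a methoxyl (C6'), so the C4–C3–C2 chain ends at a doubly ortho-substituted aryl group. The target has no stereocentre; every sp3 centre met on the way is temporary and needs no control. Three sensitivities limit the chemistry: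

- The C5 methoxyl, peri to the C4 carbonyl, is the first ether to fall to Lewis acids. The C6 hydroxyl therefore cannot be uncovered by selective demethylation and must arrive already differentiated.
- Ring A becomes a quinone as soon as two para oxygens are free in the presence of an oxidant.
- The C2=C3 enone should not be over-reduced in the last step.

The feature that opens the structure is the run C6 (OH), C7 (OMe), C8 (OMe), C8a (O1), with the C6 and C8a oxygens para. These four carbons map onto dimethyl squarate after a ring expansion, and C5 (OMe) and C4a (carbon chain) form a two-carbon enol ether unit that can be brought in as an alkenyl group.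

## Retrosynthesis

**21 from 20.** The two O–benzyl bonds of bis(benzyl ether) 20 are cut. Benzyl is chosen for both phenols so that one hydrogenolysis frees them together and leaves the four methyl ethers alone. A Lewis-acid deprotection would strip the C5 methoxyl.

**20 from 18.** The O1–C2 bond is cut to give ortho-hydroxyaryl ynone 18. Against a 1,3-diketone closure, the ynone has the advantage that C4, C3, C2 and ring B are already joined in the right oxidation state. The forward step needs 6-endo rather than 5-exo attack of the phenol. A secondary amine secures this by first forming enaminone 19.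

**18 from 15.** Ynone 18 goes back by oxidation level to carbinol 17, by two Si–O bonds to bis(silyl ether) 16, and by one O–benzyl bond to phenol 15. In 15 the C6 hydroxyl is the only free phenol, so its benzylation needs no selectivity.

**15 from 12 (key disconnection).** The C5–C6 bond of ring A is cut and the C6/C8a carbons are rejoined as a four-membered ring. Phenol 15 thus becomes the 4-alkenyl-4-(silyloxy)cyclobutenone 12 through dienylketene 13 and dienone 14. No other cut of ring A delivers five correctly differentiated oxygens in one step. The ketene carbon becomes the free C6 hydroxyl, the silylated carbinol carbon becomes C8a, the two squarate methoxyls become the C7 and C8 methoxyls, and the enol ether supplies the C5 methoxyl. Silylating the tertiary carbinol is a deliberate refinement over the free carbinol. It tells the two para oxygens apart, avoids an air-sensitive hydroquinone, and blocks capture of the ketene by the hydroxyl. The precursor is much simpler: an aromatic ring is exchanged for a squarate adduct.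

**12 from 8 and 9.** The bond between the carbinol carbon and the alkenyl carbon (the future C8a–C4a bond) is cut. Silyl ether 12 comes from carbinol 11, and 11 from vinyllithium 10 and dimethyl squarate 9. Vinyllithium 10 is made from vinyl bromide 8 by halogen–metal exchange. The forward reaction needs a vinyllithium that survives at low temperature. The cis arrangement of lithium and methoxyl in 10 is the one that does.

**8 from 3 and 5.** Silyl ether 8 comes from carbinol 7. The bond between the carbinol carbon (future C4) and the alkyne carbon (future C3) of 7 is cut to give lithium acetylide 6 and aldehyde 5. This is the only polar cut that uses an aldehyde available in one step. The acetylide must add 1,2 to a β-methoxy enal, as hard lithium nucleophiles do.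

**Starting materials.** Aldehyde 5 is the O-methyl enol ether of bromomalonaldehyde 4. Acetylide 6 comes from alkyne 3, alkyne 3 from aldehyde 2 by one-carbon homologation, and 2 from 2-hydroxy-6-methoxybenzaldehyde 1 by benzylation. Ring B therefore arrives with both its oxygens in place.

## Roads not taken

**Alternative 1:** The cut goes through O1–C8a and C4–C4a of ynone A1.

- Forward step: a symmetric tetraoxygenated aryne, released from silyl triflate A2, is attacked by the carboxylate of arylpropiolic acid A3. The resulting aryl anion takes the acyl carbon through a four-membered transition state, so the aryne inserts into the C–O bond of the acid.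
- Merits: it is the most convergent road. A1, the counterpart of ynone 18, is reached in one step from two fragments, and the symmetric aryne has no regiochemical question.
- Weak points: A2 is a hexasubstituted benzene with silyl, triflate and four oxygens, and it must itself be built step by step. The aryne is flanked by two methoxyls and is electron-rich, so O-arylation without acyl shift and simple protonation compete. The symmetry that helps the insertion then hurts, because the C6 and C7 oxygens are both benzyl ethers and must be told apart afterwards by selective 7-O-methylation.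
- Comparison: Alternative 1 is clearly better in convergence at the ynone stage. The chosen plan offers in return that every ring A oxygen is differentiated from the moment ring A forms, and that no late regioselective alkylation is needed.

**Alternative 2:** The cut is the C2'–O bond of ring B, made from a C3 carboxyl.

- Forward step: anodic oxidation of flavone-3-carboxylic acid A5 gives an acyloxy radical that adds to C2'. Further oxidation and proton loss close lactone A4. Hydrolysis and decarboxylation would then reveal the C2' hydroxyl and C3–H.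
- Merits: the flavone core could be assembled by robust classical chemistry with stable intermediates and no cryogenic organolithium steps. In that respect it is the better road. The carboxyl is a traceless directing group.
- Weak points: it spends its key step on an oxygen that is commercially available in aldehyde 1. It leaves the real difficulty, the differentiated pentaoxygenated ring A, to be solved separately. The electron-rich ring A is likely to be oxidised at the anode before the carboxylate. The acyloxy radical can also attack the methoxy-bearing ortho carbon, and removal of the carboxyl costs further steps.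
- Comparison: the chosen plan concentrates its key step on ring A, where the target is hard.

**Alternative 3:** The cut goes through C1'–C2', C2'–C3' and C5'–C6' of ring B in phenol A6.

- Forward step: cyclobutenone A7 opens to vinylketene, which adds (2+2) to alkynyl ether A8. A 4π opening and 6π closure follow and give the 2-hydroxy-6-methoxyphenyl ring.
- Merits: it uses the same pericyclic logic as the chosen plan. It delivers the C2' hydroxyl free, so only one benzyl group remains to be removed. In protecting-group economy on ring B it is better.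
- Weak points: A8 is a push–pull ynol ether conjugated to the chromone, so it is a poor partner for a ketene. The parent A7 is volatile and its vinylketene dimerises readily. The chromone with a differentiated C6 oxygen must still be made by other means.
- Comparison: the chosen plan applies the ring expansion to the ring that cannot be bought, and buys the one that can.

Key step: step 8

Assumptions:
- The O-methylation in step 3 is taken to give the (Z)-enol ether (bromine cis to methoxyl), as expected for a push–pull enal. This geometry is drawn through compound 12 and is erased in step 8.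
- Compounds with one sp3 carbinol centre are racemic, and those with two are mixtures of racemic diastereomers.
- TBS stands for tert-butyldimethylsilyl and Bn for benzyl.

## Route

Step 1
Reactants: 1 2-hydroxy-6-methoxybenzaldehyde
Product: 2 2-(benzyloxy)-6-methoxybenzaldehyde
Conditions: BnBr, K2CO3, DMF, 60 °C
Reagents that add atoms: benzyl bromide, BrCc1ccccc1
Why: Williamson etherification of the phenoxide; the aldehyde has no enolisable position and is untouched.

Step 2
Reactants: 2 2-(benzyloxy)-6-methoxybenzaldehyde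
Product: 3 1-(benzyloxy)-2-ethynyl-3-methoxybenzene
Conditions: MeC(O)C(N2)P(O)(OMe)2, K2CO3, MeOH, 0 °C to rt
Reagents that add atoms: dimethyl (1-diazo-2-oxopropyl)phosphonate, COP(=O)(OC)C(=[N+]=[N-])C(C)=O
Why: Ohira–Bestmann variant of the Seyferth–Gilbert homologation; the diazomethylphosphonate formed by methanolysis olefinates the aldehyde, and loss of N2 with 1,2-hydrogen shift gives the terminal alkyne under conditions that spare the benzyl ether.

Step 3
Reactants: 4 bromomalonaldehyde
Product: 5 (2Z)-2-bromo-3-methoxyprop-2-enal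
Conditions: Me3SiCHN2, MeOH/PhMe, 0 °C
Reagents that add atoms: (trimethylsilyl)diazomethane, C[Si](C)(C)C=[N+]=[N-]
Why: O-methylation of a strongly acidic enol (a vinylogous formic acid) by a diazoalkane; the two carbonyls of 4 are equivalent, so only one constitution can form, and the methoxyl should settle trans to the formyl group.

Step 4
Reactants: 3 1-(benzyloxy)-2-ethynyl-3-methoxybenzene; 5 (2Z)-2-bromo-3-methoxyprop-2-enal
Product: 7 (1Z)-5-[2-(benzyloxy)-6-methoxyphenyl]-2-bromo-1-methoxypent-1-en-4-yn-3-ol (racemic), via lithium acetylide 6 (not isolated)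
Conditions: n-BuLi, THF, −78 °C; then 5, −78 °C; aq NH4Cl; Et3N-washed silica
Reagents that add atoms: none
Why: 1,2-addition of a lithium acetylide to the aldehyde of a β-alkoxy enal, the normal course for hard lithium nucleophiles at low temperature; the carbinol centre forms without control, and the buffered work-up avoids acid-induced allylic transposition of the enol ether alcohol.

Step 5
Reactants: 7 (1Z)-5-[2-(benzyloxy)-6-methoxyphenyl]-2-bromo-1-methoxypent-1-en-4-yn-3-ol
Product: 8 tert-butyl{[(1Z)-5-[2-(benzyloxy)-6-methoxyphenyl]-2-bromo-1-methoxypent-1-en-4-yn-3-yl]oxy}dimethylsilane (racemic)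
Conditions: TBSCl, imidazole, DMF, 0 °C to rt
Reagents that add atoms: tert-butyldimethylsilyl chloride, CC(C)(C)[Si](C)(C)Cl
Why: standard silylation of a secondary alcohol under basic conditions that spare the enol ether; it removes the acidic proton before the lithiation and blocks ionisation of the allylic carbinol.

Step 6
Reactants: 8 tert-butyl{[(1Z)-5-[2-(benzyloxy)-6-methoxyphenyl]-2-bromo-1-methoxypent-1-en-4-yn-3-yl]oxy}dimethylsilane; 9 dimethyl squarate
Product: 11 4-{(1Z)-5-[2-(benzyloxy)-6-methoxyphenyl]-3-[(tert-butyldimethylsilyl)oxy]-1-methoxypent-1-en-4-yn-2-yl}-4-hydroxy-2,3-dimethoxycyclobut-2-en-1-one (mixture of racemic diastereomers), via vinyllithium 10 (not isolated)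
Conditions: t-BuLi (2 equiv), Et2O, −78 °C; then added to 9, THF, −78 °C; aq NH4Cl at −78 °C
Reagents that add atoms: none
Why: bromine–lithium exchange with retention gives a vinyllithium whose lithium is cis to the methoxyl, the arrangement in which β-alkoxyvinyllithiums are stabilised by coordination and cannot undergo anti elimination; 1,2-addition to one carbonyl of dimethyl squarate is the standard entry to 4-substituted 4-hydroxycyclobutenones, and the new carbinol centre is formed without control because it is destroyed in step 8.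

Step 7
Reactants: 11 4-{(1Z)-5-[2-(benzyloxy)-6-methoxyphenyl]-3-[(tert-butyldimethylsilyl)oxy]-1-methoxypent-1-en-4-yn-2-yl}-4-hydroxy-2,3-dimethoxycyclobut-2-en-1-one
Product: 12 4-{(1Z)-5-[2-(benzyloxy)-6-methoxyphenyl]-3-[(tert-butyldimethylsilyl)oxy]-1-methoxypent-1-en-4-yn-2-yl}-4-[(tert-butyldimethylsilyl)oxy]-2,3-dimethoxycyclobut-2-en-1-one (mixture of racemic diastereomers)
Conditions: TBSOTf, 2,6-lutidine, CH2Cl2, −78 to 0 °C
Reagents that add atoms: tert-butyldimethylsilyl trifluoromethanesulfonate, CC(C)(C)[Si](C)(C)OS(=O)(=O)C(F)(F)F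
Why: silylation of a tertiary alcohol with a silyl triflate and a hindered pyridine base, which buffers the acid so that neither the enol ether nor the carbinol carbon ionises; the silyl group marks the future C8a oxygen.

Step 8
Reactants: 12 4-{(1Z)-5-[2-(benzyloxy)-6-methoxyphenyl]-3-[(tert-butyldimethylsilyl)oxy]-1-methoxypent-1-en-4-yn-2-yl}-4-[(tert-butyldimethylsilyl)oxy]-2,3-dimethoxycyclobut-2-en-1-one
Product: 15 3-{3-[2-(benzyloxy)-6-methoxyphenyl]-1-[(tert-butyldimethylsilyl)oxy]prop-2-yn-1-yl}-4-[(tert-butyldimethylsilyl)oxy]-2,5,6-trimethoxyphenol (racemic), via dienylketene 13 (not isolated), via cyclohexa-2,4-dienone 14 (not isolated)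
Conditions: PhMe (degassed, dilute), 110 °C, Ar
Reagents that add atoms: none
Why: This is the Moore rearrangement of a squarate-derived 4-alkenyl-4-(silyloxy)cyclobutenone, an established thermal route to highly oxygenated phenols and quinones. Heating cleaves the bond between the carbonyl carbon and the carbinol carbon by conrotatory 4π electrocyclic opening and gives dienylketene 13. A 6π electrocyclisation then joins the ketene carbon to the methoxy-bearing alkene carbon, which forms the C5–C6 bond and closes ring A as the six-membered dienone 14; enolisation gives phenol 15. The selectivity the step needs is torquoselectivity: the alkenyl group must rotate inward to lie cis to the ketene, and the silyloxy donor on the carbinol carbon secures this because oxygen donors rotate outward. Regiochemistry is fixed by connectivity, since the ketene carbon can reach only the enol ether carbon through a six-membered transition state, and the cis methoxyl is tolerated because the ketene terminus has no inward substituent. No lasting stereocentre is made: the sp3 carbon of 14 is lost on aromatisation and the side-chain carbinol centre is untouched and racemic. The ketene oxygen emerges as the free C6 hydroxyl while the C8a oxygen stays silylated, so the two para oxygens are differentiated in the same step. Dilute, degassed, acid-free conditions keep the ketene from intermolecular capture and the enol ether from hydrolysis.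

Step 9
Reactants: 15 3-{3-[2-(benzyloxy)-6-methoxyphenyl]-1-[(tert-butyldimethylsilyl)oxy]prop-2-yn-1-yl}-4-[(tert-butyldimethylsilyl)oxy]-2,5,6-trimethoxyphenol
Product: 16 1-(benzyloxy)-3-{3-[2-(benzyloxy)-6-methoxyphenyl]-1-[(tert-butyldimethylsilyl)oxy]prop-2-yn-1-yl}-4-[(tert-butyldimethylsilyl)oxy]-2,5,6-trimethoxybenzene (racemic)
Conditions: BnBr, K2CO3, acetone, 50 °C
Reagents that add atoms: benzyl bromide, BrCc1ccccc1
Why: Williamson benzylation of the only free phenol; 2,6-dimethoxyphenols alkylate readily, and anhydrous carbonate in acetone should leave the hindered aryl silyl ether in place.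

Step 10
Reactants: 16 1-(benzyloxy)-3-{3-[2-(benzyloxy)-6-methoxyphenyl]-1-[(tert-butyldimethylsilyl)oxy]prop-2-yn-1-yl}-4-[(tert-butyldimethylsilyl)oxy]-2,5,6-trimethoxybenzene
Product: 17 4-(benzyloxy)-2-{3-[2-(benzyloxy)-6-methoxyphenyl]-1-hydroxyprop-2-yn-1-yl}-3,5,6-trimethoxyphenol (racemic)
Conditions: Bu4NF, AcOH, THF, 0 °C to rt
Reagents that add atoms: none
Why: fluoride cleavage of the aryl and the secondary silyl ether in one operation; the acetic acid buffer keeps the phenoxide from attacking the alkyne and the propargylic alcohol from isomerising.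

Step 11
Reactants: 17 4-(benzyloxy)-2-{3-[2-(benzyloxy)-6-methoxyphenyl]-1-hydroxyprop-2-yn-1-yl}-3,5,6-trimethoxyphenol
Product: 18 1-[3-(benzyloxy)-6-hydroxy-2,4,5-trimethoxyphenyl]-3-[2-(benzyloxy)-6-methoxyphenyl]prop-2-yn-1-one
Conditions: MnO2, CH2Cl2, rt
Reagents that add atoms: none
Why: MnO2 oxidation of a benzylic and propargylic alcohol to the ynone, the usual preparation of ortho-hydroxyaryl ynones; with the C6 oxygen benzylated the ring cannot be oxidised to a quinone.

Step 12
Reactants: 18 1-[3-(benzyloxy)-6-hydroxy-2,4,5-trimethoxyphenyl]-3-[2-(benzyloxy)-6-methoxyphenyl]prop-2-yn-1-one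
Product: 20 6-(benzyloxy)-2-[2-(benzyloxy)-6-methoxyphenyl]-5,7,8-trimethoxy-4H-chromen-4-one, via enaminone 19 (not isolated)
Conditions: Et2NH, EtOH, rt to 50 °C
Reagents that add atoms: none
Why: conjugate addition of the secondary amine to the ynone gives a β-amino enone, and the ortho phenol then displaces the amine at the β-carbon by intramolecular addition–elimination; this amine-mediated 6-endo closure gives the chromone where carbonate bases can give the 5-exo aurone.

Step 13
Reactants: 20 6-(benzyloxy)-2-[2-(benzyloxy)-6-methoxyphenyl]-5,7,8-trimethoxy-4H-chromen-4-one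
Product: 21 6-hydroxy-2-(2-hydroxy-6-methoxyphenyl)-5,7,8-trimethoxy-4H-chromen-4-one (6,2'-dihydroxy-5,7,8,6'-tetramethoxyflavone)
Conditions: H2 (1 atm), Pd/C, EtOAc/MeOH, rt
Reagents that add atoms: none
Why: hydrogenolysis of both aryl benzyl ethers; methyl ethers are inert and the pyranone double bond is normally retained when the reaction is stopped at full debenzylation.

## Compound list

1 | 2-hydroxy-6-methoxybenzaldehyde | COc1cccc(O)c1C=O | starting material
2 | 2-(benzyloxy)-6-methoxybenzaldehyde | COc1cccc(OCc2ccccc2)c1C=O | intermediate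
3 | 1-(benzyloxy)-2-ethynyl-3-methoxybenzene | COc1cccc(OCc2ccccc2)c1C#C | intermediate
4 | bromomalonaldehyde (2-bromopropanedial, present as its enol) | O=CC(Br)C=O | starting material
5 | (2Z)-2-bromo-3-methoxyprop-2-enal | CO/C=C(\Br)C=O | intermediate
6 | lithium [2-(benzyloxy)-6-methoxyphenyl]acetylide | [Li]C#Cc1c(OC)cccc1OCc1ccccc1 | intermediate (not isolated)
7 | (1Z)-5-[2-(benzyloxy)-6-methoxyphenyl]-2-bromo-1-methoxypent-1-en-4-yn-3-ol (racemic) | CO/C=C(\Br)C(O)C#Cc1c(OC)cccc1OCc1ccccc1 | intermediate
8 | tert-butyl{[(1Z)-5-[2-(benzyloxy)-6-methoxyphenyl]-2-bromo-1-methoxypent-1-en-4-yn-3-yl]oxy}dimethylsilane (racemic) | CO/C=C(\Br)C(O[Si](C)(C)C(C)(C)C)C#Cc1c(OC)cccc1OCc1ccccc1 | intermediate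
9 | dimethyl squarate (3,4-dimethoxycyclobut-3-ene-1,2-dione) | COC1=C(OC)C(=O)C1=O | starting material
10 | {(1E)-5-[2-(benzyloxy)-6-methoxyphenyl]-3-[(tert-butyldimethylsilyl)oxy]-1-methoxypent-1-en-4-yn-2-yl}lithium (lithium cis to methoxyl, racemic) | CO/C=C(\[Li])C(O[Si](C)(C)C(C)(C)C)C#Cc1c(OC)cccc1OCc1ccccc1 | intermediate (not isolated)
11 | 4-{(1Z)-5-[2-(benzyloxy)-6-methoxyphenyl]-3-[(tert-butyldimethylsilyl)oxy]-1-methoxypent-1-en-4-yn-2-yl}-4-hydroxy-2,3-dimethoxycyclobut-2-en-1-one (mixture of racemic diastereomers) | O=C1C(OC)=C(OC)C1(O)/C(=C\OC)C(O[Si](C)(C)C(C)(C)C)C#Cc1c(OC)cccc1OCc1ccccc1 | intermediate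
12 | 4-{(1Z)-5-[2-(benzyloxy)-6-methoxyphenyl]-3-[(tert-butyldimethylsilyl)oxy]-1-methoxypent-1-en-4-yn-2-yl}-4-[(tert-butyldimethylsilyl)oxy]-2,3-dimethoxycyclobut-2-en-1-one (mixture of racemic diastereomers) | O=C1C(OC)=C(OC)C1(O[Si](C)(C)C(C)(C)C)/C(=C\OC)C(O[Si](C)(C)C(C)(C)C)C#Cc1c(OC)cccc1OCc1ccccc1 | intermediate
13 | (3Z,5Z)-5-{3-[2-(benzyloxy)-6-methoxyphenyl]-1-[(tert-butyldimethylsilyl)oxy]prop-2-yn-1-yl}-4-[(tert-butyldimethylsilyl)oxy]-2,3,6-trimethoxyhexa-1,3,5-trien-1-one (dienylketene, racemic) | O=C=C(OC)/C(OC)=C(/O[Si](C)(C)C(C)(C)C)\C(=C/OC)C(O[Si](C)(C)C(C)(C)C)C#Cc1c(OC)cccc1OCc1ccccc1 | intermediate (not isolated)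
14 | 5-{3-[2-(benzyloxy)-6-methoxyphenyl]-1-[(tert-butyldimethylsilyl)oxy]prop-2-yn-1-yl}-4-[(tert-butyldimethylsilyl)oxy]-2,3,6-trimethoxycyclohexa-2,4-dien-1-one (mixture of racemic diastereomers) | O=C1C(OC)=C(OC)C(O[Si](C)(C)C(C)(C)C)=C(C(O[Si](C)(C)C(C)(C)C)C#Cc2c(OC)cccc2OCc2ccccc2)C1OC | intermediate (not isolated)
15 | 3-{3-[2-(benzyloxy)-6-methoxyphenyl]-1-[(tert-butyldimethylsilyl)oxy]prop-2-yn-1-yl}-4-[(tert-butyldimethylsilyl)oxy]-2,5,6-trimethoxyphenol (racemic) | COc1c(O)c(OC)c(OC)c(O[Si](C)(C)C(C)(C)C)c1C(O[Si](C)(C)C(C)(C)C)C#Cc1c(OC)cccc1OCc1ccccc1 | intermediate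
16 | 1-(benzyloxy)-3-{3-[2-(benzyloxy)-6-methoxyphenyl]-1-[(tert-butyldimethylsilyl)oxy]prop-2-yn-1-yl}-4-[(tert-butyldimethylsilyl)oxy]-2,5,6-trimethoxybenzene (racemic) | COc1c(OCc2ccccc2)c(OC)c(OC)c(O[Si](C)(C)C(C)(C)C)c1C(O[Si](C)(C)C(C)(C)C)C#Cc1c(OC)cccc1OCc1ccccc1 | intermediate
17 | 4-(benzyloxy)-2-{3-[2-(benzyloxy)-6-methoxyphenyl]-1-hydroxyprop-2-yn-1-yl}-3,5,6-trimethoxyphenol (racemic) | COc1c(OCc2ccccc2)c(OC)c(OC)c(O)c1C(O)C#Cc1c(OC)cccc1OCc1ccccc1 | intermediate
18 | 1-[3-(benzyloxy)-6-hydroxy-2,4,5-trimethoxyphenyl]-3-[2-(benzyloxy)-6-methoxyphenyl]prop-2-yn-1-one | COc1c(OCc2ccccc2)c(OC)c(OC)c(O)c1C(=O)C#Cc1c(OC)cccc1OCc1ccccc1 | intermediate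
19 | 1-[3-(benzyloxy)-6-hydroxy-2,4,5-trimethoxyphenyl]-3-[2-(benzyloxy)-6-methoxyphenyl]-3-(diethylamino)prop-2-en-1-one (alkene geometry not fixed) | COc1c(OCc2ccccc2)c(OC)c(OC)c(O)c1C(=O)C=C(N(CC)CC)c1c(OC)cccc1OCc1ccccc1 | intermediate (not isolated)
20 | 6-(benzyloxy)-2-[2-(benzyloxy)-6-methoxyphenyl]-5,7,8-trimethoxy-4H-chromen-4-one | COc1cccc(OCc2ccccc2)c1-c1cc(=O)c2c(OC)c(OCc3ccccc3)c(OC)c(OC)c2o1 | intermediate
21 | 6-hydroxy-2-(2-hydroxy-6-methoxyphenyl)-5,7,8-trimethoxy-4H-chromen-4-one | COc1cccc(O)c1-c1cc(=O)c2c(OC)c(O)c(OC)c(OC)c2o1 | target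

## Step count and risks

Total: 13 steps. Longest linear sequence: 12 steps (steps 1, 2 and 4 to 13, from compound 1); the branch from compound 4 contributes step 3.

**Step 8 (key step).** The 6π closure may be slowed by the crowded, cis-methoxylated alkene terminus, so that the dienylketene is lost to dimerisation or to capture by traces of water. The doubly activated silyloxy carbinol may also lose silanol at 110 °C. The fallback keeps the ring expansion but runs it on a small alkenyl unit and attaches ring B afterwards. It sets out from 5.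
- Acetalisation of 5 with HC(OMe)3 and acid in MeOH gives (Z)-2-bromo-1,3,3-trimethoxyprop-1-ene F1.
- Bromine–lithium exchange and addition to 9, as in step 6, give 4-hydroxy-2,3-dimethoxy-4-[(1E)-1,3,3-trimethoxyprop-1-en-2-yl]cyclobut-2-en-1-one F2.
- Silylation as in step 7 gives 4-[(tert-butyldimethylsilyl)oxy]-2,3-dimethoxy-4-[(1E)-1,3,3-trimethoxyprop-1-en-2-yl]cyclobut-2-en-1-one F3.
- Thermolysis in toluene gives 4-[(tert-butyldimethylsilyl)oxy]-3-(dimethoxymethyl)-2,5,6-trimethoxyphenol F4.
- Benzylation gives [4-(benzyloxy)-2-(dimethoxymethyl)-3,5,6-trimethoxyphenoxy](tert-butyl)dimethylsilane F5.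
- Mild aqueous acid gives 3-(benzyloxy)-6-[(tert-butyldimethylsilyl)oxy]-2,4,5-trimethoxybenzaldehyde F6.
- Addition of acetylide 6 gives 1-[3-(benzyloxy)-6-[(tert-butyldimethylsilyl)oxy]-2,4,5-trimethoxyphenyl]-3-[2-(benzyloxy)-6-methoxyphenyl]prop-2-yn-1-ol F7, wherever the silyl group then sits.
- Bu4NF removes the silyl group, and the route is rejoined at 17.

**Step 6.** The β-silyloxy vinyllithium 10 may suffer a 1,3 oxygen-to-carbon silyl shift (retro-Brook), intermolecular proton transfer from the propargylic C–H, or β-elimination before it meets the squarate. The fallback removes the silyl group from the organometallic. It sets out from 7, which is deprotonated with one equivalent of n-BuLi and then exchanged with t-BuLi. The resulting alkoxide-bearing vinyllithium has a less acidic neighbouring C–H and no silicon to migrate. Addition to 9 gives 4-{(1Z)-5-[2-(benzyloxy)-6-methoxyphenyl]-3-hydroxy-1-methoxypent-1-en-4-yn-2-yl}-4-hydroxy-2,3-dimethoxycyclobut-2-en-1-one F8. Double silylation with TBSOTf and 2,6-lutidine brings it back to the route at 12.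

**Step 9.** Carbonate may remove the aryl silyl ether so that both phenolic oxygens are benzylated, or the doubly flanked C6 hydroxyl may alkylate sluggishly. The fallback gives up the C6 protecting group and accepts a redox detour. It sets out from 15.
- Bu4NF gives 2-{3-[2-(benzyloxy)-6-methoxyphenyl]-1-hydroxyprop-2-yn-1-yl}-3,5,6-trimethoxybenzene-1,4-diol F9.
- MnO2 oxidises both the hydroquinone and the carbinol to 2-{3-[2-(benzyloxy)-6-methoxyphenyl]prop-2-ynoyl}-3,5,6-trimethoxycyclohexa-2,5-diene-1,4-dione F10.
- Aqueous Na2S2O4 reduces the quinone to 3-[2-(benzyloxy)-6-methoxyphenyl]-1-(2,5-dihydroxy-3,4,6-trimethoxyphenyl)prop-2-yn-1-one F11.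
- Et2NH under argon closes ring C to 2-[2-(benzyloxy)-6-methoxyphenyl]-6-hydroxy-5,7,8-trimethoxy-4H-chromen-4-one F12.
- Hydrogenolysis over Pd/C rejoins the route at 21.

**Step 12.** The phenoxide may attack the α-alkyne carbon in a 5-exo closure and give an aurone, or amine addition may stall at the β-carbon, which is shielded by the 2,6-disubstituted ring B. The fallback closes ring C from a 1,3-diketone. It sets out from 18.
- The smaller and more nucleophilic pyrrolidine adds to give 1-[3-(benzyloxy)-6-hydroxy-2,4,5-trimethoxyphenyl]-3-[2-(benzyloxy)-6-methoxyphenyl]-3-(pyrrolidin-1-yl)prop-2-en-1-one F13.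
- Dilute aqueous HCl in THF hydrolyses it to 1-[3-(benzyloxy)-6-hydroxy-2,4,5-trimethoxyphenyl]-3-[2-(benzyloxy)-6-methoxyphenyl]propane-1,3-dione F14.
- Cyclodehydration with TsOH in toluene rejoins the route at 20.

## Further compounds

F1 | step 8 | (Z)-2-bromo-1,3,3-trimethoxyprop-1-ene | CO/C=C(\Br)C(OC)OC
F2 | step 8 | 4-hydroxy-2,3-dimethoxy-4-[(1E)-1,3,3-trimethoxyprop-1-en-2-yl]cyclobut-2-en-1-one (racemic) | O=C1C(OC)=C(OC)C1(O)/C(=C\OC)C(OC)OC
F3 | step 8 | 4-[(tert-butyldimethylsilyl)oxy]-2,3-dimethoxy-4-[(1E)-1,3,3-trimethoxyprop-1-en-2-yl]cyclobut-2-en-1-one (racemic) | O=C1C(OC)=C(OC)C1(O[Si](C)(C)C(C)(C)C)/C(=C\OC)C(OC)OC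
F4 | step 8 | 4-[(tert-butyldimethylsilyl)oxy]-3-(dimethoxymethyl)-2,5,6-trimethoxyphenol | COc1c(O)c(OC)c(OC)c(O[Si](C)(C)C(C)(C)C)c1C(OC)OC
F5 | step 8 | [4-(benzyloxy)-2-(dimethoxymethyl)-3,5,6-trimethoxyphenoxy](tert-butyl)dimethylsilane | COc1c(OCc2ccccc2)c(OC)c(OC)c(O[Si](C)(C)C(C)(C)C)c1C(OC)OC
F6 | step 8 | 3-(benzyloxy)-6-[(tert-butyldimethylsilyl)oxy]-2,4,5-trimethoxybenzaldehyde | COc1c(OCc2ccccc2)c(OC)c(OC)c(O[Si](C)(C)C(C)(C)C)c1C=O
F7 | step 8 | 1-[3-(benzyloxy)-6-[(tert-butyldimethylsilyl)oxy]-2,4,5-trimethoxyphenyl]-3-[2-(benzyloxy)-6-methoxyphenyl]prop-2-yn-1-ol (racemic) | COc1c(OCc2ccccc2)c(OC)c(OC)c(O[Si](C)(C)C(C)(C)C)c1C(O)C#Cc1c(OC)cccc1OCc1ccccc1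
F8 | step 6 | 4-{(1Z)-5-[2-(benzyloxy)-6-methoxyphenyl]-3-hydroxy-1-methoxypent-1-en-4-yn-2-yl}-4-hydroxy-2,3-dimethoxycyclobut-2-en-1-one (mixture of racemic diastereomers) | O=C1C(OC)=C(OC)C1(O)/C(=C\OC)C(O)C#Cc1c(OC)cccc1OCc1ccccc1
F9 | step 9 | 2-{3-[2-(benzyloxy)-6-methoxyphenyl]-1-hydroxyprop-2-yn-1-yl}-3,5,6-trimethoxybenzene-1,4-diol (racemic) | COc1c(O)c(OC)c(OC)c(O)c1C(O)C#Cc1c(OC)cccc1OCc1ccccc1
F10 | step 9 | 2-{3-[2-(benzyloxy)-6-methoxyphenyl]prop-2-ynoyl}-3,5,6-trimethoxycyclohexa-2,5-diene-1,4-dione | COC1=C(OC)C(=O)C(C(=O)C#Cc2c(OC)cccc2OCc2ccccc2)=C(OC)C1=O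
F11 | step 9 | 3-[2-(benzyloxy)-6-methoxyphenyl]-1-(2,5-dihydroxy-3,4,6-trimethoxyphenyl)prop-2-yn-1-one | COc1c(O)c(OC)c(OC)c(O)c1C(=O)C#Cc1c(OC)cccc1OCc1ccccc1
F12 | step 9 | 2-[2-(benzyloxy)-6-methoxyphenyl]-6-hydroxy-5,7,8-trimethoxy-4H-chromen-4-one | COc1cccc(OCc2ccccc2)c1-c1cc(=O)c2c(OC)c(O)c(OC)c(OC)c2o1
F13 | step 12 | 1-[3-(benzyloxy)-6-hydroxy-2,4,5-trimethoxyphenyl]-3-[2-(benzyloxy)-6-methoxyphenyl]-3-(pyrrolidin-1-yl)prop-2-en-1-one (alkene geometry not fixed) | COc1c(OCc2ccccc2)c(OC)c(OC)c(O)c1C(=O)C=C(N1CCCC1)c1c(OC)cccc1OCc1ccccc1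
F14 | step 12 | 1-[3-(benzyloxy)-6-hydroxy-2,4,5-trimethoxyphenyl]-3-[2-(benzyloxy)-6-methoxyphenyl]propane-1,3-dione | COc1c(OCc2ccccc2)c(OC)c(OC)c(O)c1C(=O)CC(=O)c1c(OC)cccc1OCc1ccccc1
A1 | alternative 1 | 1-[3,4-bis(benzyloxy)-6-hydroxy-2,5-dimethoxyphenyl]-3-[2-methoxy-6-(methoxymethoxy)phenyl]prop-2-yn-1-one | COCOc1cccc(OC)c1C#CC(=O)c1c(O)c(OC)c(OCc2ccccc2)c(OCc2ccccc2)c1OC
A2 | alternative 1 | 3,4-bis(benzyloxy)-2,5-dimethoxy-6-(trimethylsilyl)phenyl trifluoromethanesulfonate | COc1c(OCc2ccccc2)c(OCc2ccccc2)c(OC)c(OS(=O)(=O)C(F)(F)F)c1[Si](C)(C)C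
A3 | alternative 1 | 3-[2-methoxy-6-(methoxymethoxy)phenyl]prop-2-ynoic acid | COCOc1cccc(OC)c1C#CC(=O)O
A4 | alternative 2 | pivalate of the ring B-fused lactone (a chromeno[4,3-b]chromene-6,7-dione) | COc1cccc2oc(=O)c3c(=O)c4c(OC)c(OC(=O)C(C)(C)C)c(OC)c(OC)c4oc3c12
A5 | alternative 2 | 5,7,8-trimethoxy-2-(2-methoxyphenyl)-4-oxo-6-(pivaloyloxy)-4H-chromene-3-carboxylic acid | COc1ccccc1-c1oc2c(OC)c(OC)c(OC(=O)C(C)(C)C)c(OC)c2c(=O)c1C(=O)O
A6 | alternative 3 | 6-(benzyloxy)-2-(2-hydroxy-6-methoxyphenyl)-5,7,8-trimethoxy-4H-chromen-4-one | COc1cccc(O)c1-c1cc(=O)c2c(OC)c(OCc3ccccc3)c(OC)c(OC)c2o1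
A7 | alternative 3 | cyclobut-2-en-1-one | O=C1CC=C1
A8 | alternative 3 | 6-(benzyloxy)-5,7,8-trimethoxy-2-(methoxyethynyl)-4H-chromen-4-one | COC#Cc1cc(=O)c2c(OC)c(OCc3ccccc3)c(OC)c(OC)c2o1
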